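**Plan**

1. Retrosynthetic cuts: the two angelate C–O bonds; the (13Z)-C12–C15 keto-enoate back to a 3-methylfuran (C12–O–C15); C11–C12 and C9=C11; C17–O; C2–O/C3–O back to a C2=C3 alkene; C3–C4 (ring A); C10–C1 and C10–C20.
2. What is left is (R)-carvone, which is ring B: its carbonyl is C9, its enone methyl is C17 on the C7=C8 bond, its stereocentre is C5 and its isopropenyl carbon is C4.
3. Forward: C10 is dialkylated (methyl, propargyl), ring A is closed across C3–C4 by a cation–alkyne cyclisation, C2/C3 are dihydroxylated, C9=O becomes C9(H)–C11–furan, C17 is oxidised, the furan is opened with singlet oxygen and the acid is methylated.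
4. Feature that makes the key step possible: C4 is a gem-dimethyl carbon bonded to ring-fusion C5, and the C2/C3 cis-diol has the oxidation level of a C2=C3 alkene, so ring A (C1–C5, C10) can be closed from an isopropenyl-derived C4 cation and a C2≡C3 alkyne on C10.
5. Stereochemistry: C5 from carvone; C10 by alkylation anti to the isopropenyl group; C2 and C3 by OsO4 anti to the axial C10 methyl; C9 by hydroboration anti to the C10 methyl; 13Z from the furan ring; angelate Z from angelic acid.

Key step: step 3

Remark: labdane numbering is used for all intermediates (C1–C10 decalin, C11–C16 side chain, C17 on C8, C18/C19 on C4, C20 on C10). Compound 3 is carried on as a C6-epimer mixture because this centre is re-enolised in step 2; its SMILES shows the expected major epimer. Compounds 19 and 20 are epimer mixtures at the masked C12 centre, which becomes the ketone, so their SMILES leave it open.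

**Route**

Step 1
Reactants: 1 (R)-(−)-carvone
Product: 3 trans-6-methylcarvone, via lithium dienolate 2 (not isolated)
Conditions: LDA (1.05 equiv), THF, −78 °C; MeI, −78 → 0 °C
Reagents that add atoms: iodomethane CI
Why: Kinetic α′-deprotonation of the enone and C-methylation of the lithium dienolate (enolate alkylation) install C20; the new centre is not controlled because it is planarised again in step 2.

Step 2
Reactants: 3 trans-6-methylcarvone
Product: 5 (5S,6S)-2,6-dimethyl-5-(prop-1-en-2-yl)-6-(prop-2-yn-1-yl)cyclohex-2-en-1-one, via lithium enolate 4 (not isolated)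
Conditions: LDA (1.1 equiv), THF, −78 → −20 °C; propargyl bromide, DMPU, −78 °C → rt
Reagents that add atoms: propargyl bromide C#CCBr
Why: Enolate alkylation at the tertiary α′-carbon creates quaternary C10, the electrophile approaching anti to the pseudoaxial isopropenyl group on C5, which should place C1 trans to C4 and the methyl cis to it (future 10β-Me/5α-H).

Step 3
Reactants: 5 propargyl ketone
Product: 6 (4aS,8aS)-4,4,7,8a-tetramethyl-8-oxo-1,4,4a,5,8,8a-hexahydronaphthalen-2-yl trifluoromethanesulfonate (trans-fused; C2–OTf, C2=C3)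
Conditions: TfOH (2.2 equiv), CH2Cl2, −78 → −40 °C; pyridine, then aq. NaHCO3
Reagents that add atoms: trifluoromethanesulfonic acid OS(=O)(=O)C(F)(F)F
Why: TfOH protonates the isopropenyl group (Markovnikov) to the tertiary C4 cation, the terminal alkyne carbon C3 adds to it and the resulting endocyclic C2 vinyl cation is captured by triflate. The closest known reaction is the triflic acid promoted cationic carbocyclisation of alkene-tethered terminal alkynes to cyclohexenyl triflates (alkyne-terminated cation–π cyclisation). Ring A (C1–C5, C10) closes by C3–C4 bond formation in the 6-endo-dig mode, since the 5-exo alternative would pass through a primary exocyclic vinyl cation. No new stereocentre is formed (C4 carries two methyls); the trans ring fusion follows from the trans C1/C4 substituents set in step 2, which are both equatorial in the chair-like transition state with the C10 methyl axial. The step needs protonation of the 1,1-disubstituted alkene in preference to the alkyne and capture of the cation before proton loss toward C5; the higher basicity of the alkene, the six-membered transition state and the low temperature should secure this, while the enone only binds one equivalent of acid and cannot aromatise because C10 is quaternary. The product holds the leaving group and the double bond exactly on C2 and C3, the carbons of the later diol.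

Step 4
Reactants: 6 enol triflate
Product: 7 (4aS,8aS)-2,5,5,8a-tetramethyl-4a,5,8,8a-tetrahydronaphthalen-1(4H)-one
Conditions: Pd(OAc)2 (5 mol%), PPh3 (10 mol%), n-Bu3N, HCO2H, DMF, 60 °C
Reagents that add atoms: none
Why: Palladium-catalysed formate hydrogenolysis of an enol triflate (Cacchi reduction) replaces C2–OTf by C2–H, leaves the C2=C3 alkene in place and does not touch the enone; no stereocentre is formed.

Step 5
Reactants: 7 dienone
Product: 8 (4aS,6S,7R,8aS)-6,7-dihydroxy-2,5,5,8a-tetramethyl-4a,5,6,7,8,8a-hexahydronaphthalen-1(4H)-one (2α,3α-diol)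
Conditions: OsO4 (2 mol%), NMO (1.1 equiv), acetone/H2O, 0 °C → rt
Reagents that add atoms: N-methylmorpholine N-oxide C[N+]1([O-])CCOCC1; water O
Why: Catalytic syn-dihydroxylation (Upjohn) should take the isolated cis-alkene C2=C3 rather than the electron-poor enone alkene and attack the α-face, anti to the axial C10 and 4β methyls, to set 2α,3α (2R,3S).

Step 6
Reactants: 8 diol
Product: 9 2α,3α-acetonide of 8
Conditions: 2,2-dimethoxypropane, PPTS (cat.), acetone, rt
Reagents that add atoms: 2,2-dimethoxypropane COC(C)(C)OC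
Why: Acid-catalysed transketalisation of the cis-diol gives the acetonide, which shields both hydroxyls from the ylide, the borane and the base of the next steps.

Step 7
Reactants: 9 acetonide ketone
Product: 10 acetonide diene with exocyclic C9=C11 conjugated to C7=C8
Conditions: Ph3PCH3Br, KOt-Bu, toluene, 90 °C
Reagents that add atoms: methyltriphenylphosphonium bromide C[P+](c1ccccc1)(c1ccccc1)c1ccccc1.[Br-]
Why: Wittig methylenation under the tert-butoxide/toluene protocol for hindered ketones converts C9=O into C9=C11; C10 is quaternary and C8 is sp2, so no centre can epimerise.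

Step 8
Reactants: 11 3-methylfuran
Product: 12 2-bromo-3-methylfuran
Conditions: NBS (1.0 equiv), DMF, −10 °C → rt; used at once as a solution
Reagents that add atoms: N-bromosuccinimide O=C1CCC(=O)N1Br
Why: Electrophilic bromination of the furan occurs at C2, the α-position activated by the adjacent methyl group, and gives the partner that holds C12–C16.

Step 9
Reactants: 10 acetonide diene; 12 2-bromo-3-methylfuran
Product: 14 12,15-epoxylabda-7,12,14-triene-2α,3α-diol acetonide, via B-alkyl-9-BBN 13 (not isolated)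
Conditions: 9-BBN, THF, rt → 50 °C; then 12, Pd(dppf)Cl2 (5 mol%), AsPh3, Cs2CO3, DMF/H2O, rt → 45 °C
Reagents that add atoms: none
Why: 9-BBN hydroboration of the 1,1-disubstituted diene terminus puts boron on C11 and hydrogen on C9 from the α-face anti to the axial C10 methyl (9α-H, C11 β), and B-alkyl Suzuki–Miyaura coupling of the borane with the bromofuran forms C11–C12.

Step 10
Reactants: 14 furan acetonide
Product: 15 12,15-epoxylabda-7,12,14-triene-2α,3α-diol
Conditions: AcOH/THF/H2O (3:1:1), 45 °C
Reagents that add atoms: none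
Why: Mild aqueous acid hydrolysis of the cis-fused acetonide (ketal cleavage) should leave the 2,3-dialkylfuran and the trisubstituted alkene intact.

Step 11
Reactants: 15 furan diol
Product: 16 2α,3α-bis(angeloyloxy)-12,15-epoxylabda-7,12,14-triene
Conditions: angelic acid (6 equiv), 2,4,6-trichlorobenzoyl chloride, Et3N, toluene, rt; then 15, 80 °C (no DMAP)
Reagents that add atoms: angelic acid C/C=C(/C)C(=O)O
Why: Yamaguchi-type esterification with the preformed angelic 2,4,6-trichlorobenzoic mixed anhydride acylates the equatorial 2α- and the axial 3α-hydroxyl and is the protocol that keeps the Z geometry of angelates.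

Step 12
Reactants: 16 bis-angelate
Product: 18 2α,3α-bis(angeloyloxy)-12,15-epoxylabda-7,12,14-trien-17-al, via C17 allylic alcohol 17 (not isolated)
Conditions: SeO2 (0.3 equiv), t-BuOOH, CH2Cl2, 0 °C → rt; filter; MnO2, CH2Cl2, rt
Reagents that add atoms: tert-butyl hydroperoxide CC(C)(C)OO
Why: Selenium dioxide allylic oxidation (ene reaction, then [2,3]-shift) should take the methyl on the more substituted alkene carbon C8, cis to H7, the electron-poor angelate alkenes being inert, and MnO2 then oxidises the allylic alcohol to the enal.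

Step 13
Reactants: 18 furan enal
Product: 20 2α,3α-bis(angeloyloxy)-12-hydroxy-17-oxolabda-7,13-dien-15,12-olide (γ-hydroxybutenolide), via furan endoperoxide 19 (not isolated)
Conditions: O2, tetraphenylporphyrin (cat.), i-Pr2NEt, CH2Cl2, visible light, −78 °C → rt
Reagents that add atoms: oxygen O=O
Why: Singlet-oxygen [4+2] cycloaddition across C12/C15 of the furan and base-induced Kornblum–DeLaMare fragmentation of the endoperoxide at its only bridgehead hydrogen (C15–H) give the lactol, whose ring holds C13=C14 cis; the enal and angelate alkenes are too electron-poor to react.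

Step 14
Reactants: 20 γ-hydroxybutenolide
Product: 22 methyl (13Z)-2α,3α-bis(angeloyloxy)-12,17-dioxolabda-7,13-dien-15-oate (CNP0141070.1), via potassium keto-carboxylate 21 (not isolated)
Conditions: KHCO3 (1.5 equiv), MeI, DMF, 0 °C → rt, dark
Reagents that add atoms: iodomethane CI
Why: Bicarbonate opens the lactol to the Z-keto-carboxylate, and carboxylate O-alkylation with iodomethane gives the open-chain methyl ester with the 13Z geometry inherited from the ring.

**Compound list**

1 | (R)-(−)-carvone | CC(=C)[C@@H]1CC=C(C)C(=O)C1 | starting material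
2 | lithium α′-dienolate of carvone | [Li+].[O-]C1=C[C@@H](CC=C1C)C(C)=C | intermediate
3 | (5R,6S)-2,6-dimethyl-5-(prop-1-en-2-yl)cyclohex-2-en-1-one (trans-6-methylcarvone) | C[C@@H]1C(=O)C(C)=CC[C@H]1C(C)=C | intermediate
4 | lithium enolate of 3 (C9–O, C9=C10) | [Li+].[O-]C1=C(C)[C@@H](CC=C1C)C(C)=C | intermediate
5 | (5S,6S)-2,6-dimethyl-5-(prop-1-en-2-yl)-6-(prop-2-yn-1-yl)cyclohex-2-en-1-one (propargyl trans to isopropenyl) | C#CC[C@]1(C)C(=O)C(C)=CC[C@H]1C(C)=C | intermediate
6 | (4aS,8aS)-4,4,7,8a-tetramethyl-8-oxo-1,4,4a,5,8,8a-hexahydronaphthalen-2-yl trifluoromethanesulfonate | C1=C(OS(=O)(=O)C(F)(F)F)C[C@]2(C)C(=O)C(C)=CC[C@H]2C1(C)C | intermediate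
7 | (4aS,8aS)-2,5,5,8a-tetramethyl-4a,5,8,8a-tetrahydronaphthalen-1(4H)-one | C1=CC[C@]2(C)C(=O)C(C)=CC[C@H]2C1(C)C | intermediate
8 | (4aS,6S,7R,8aS)-6,7-dihydroxy-2,5,5,8a-tetramethyl-4a,5,6,7,8,8a-hexahydronaphthalen-1(4H)-one | O[C@@H]1[C@H](O)C[C@]2(C)C(=O)C(C)=CC[C@H]2C1(C)C | intermediate
9 | 2α,3α-O-isopropylidene derivative of 8 | CC1(C)O[C@@H]2[C@H](O1)C[C@]3(C)C(=O)C(C)=CC[C@H]3C2(C)C | intermediate
10 | 9-methylidene analogue of 9 (C9=C11, C7=C8 diene) | CC1(C)O[C@@H]2[C@H](O1)C[C@]3(C)C(=C)C(C)=CC[C@H]3C2(C)C | intermediate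
11 | 3-methylfuran | Cc1ccoc1 | starting material
12 | 2-bromo-3-methylfuran | Cc1ccoc1Br | intermediate
13 | B-(C11-alkyl)-9-borabicyclo[3.3.1]nonane from 10 (9α-H) | CC1(C)O[C@@H]2[C@H](O1)C[C@]3(C)[C@@H](CB4C5CCCC4CCC5)C(C)=CC[C@H]3C2(C)C | intermediate
14 | 12,15-epoxylabda-7,12,14-triene-2α,3α-diol acetonide | CC1(C)O[C@@H]2[C@H](O1)C[C@]3(C)[C@@H](Cc4occc4C)C(C)=CC[C@H]3C2(C)C | intermediate
15 | 12,15-epoxylabda-7,12,14-triene-2α,3α-diol | O[C@@H]1[C@H](O)C[C@]2(C)[C@@H](Cc3occc3C)C(C)=CC[C@H]2C1(C)C | intermediate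
16 | 2α,3α-bis(angeloyloxy)-12,15-epoxylabda-7,12,14-triene | C/C=C(/C)C(=O)O[C@@H]1[C@H](OC(=O)/C(C)=C\C)C[C@]2(C)[C@@H](Cc3occc3C)C(C)=CC[C@H]2C1(C)C | intermediate
17 | 2α,3α-bis(angeloyloxy)-12,15-epoxylabda-7,12,14-trien-17-ol | C/C=C(/C)C(=O)O[C@@H]1[C@H](OC(=O)/C(C)=C\C)C[C@]2(C)[C@@H](Cc3occc3C)C(CO)=CC[C@H]2C1(C)C | intermediate
18 | 2α,3α-bis(angeloyloxy)-12,15-epoxylabda-7,12,14-trien-17-al | C/C=C(/C)C(=O)O[C@@H]1[C@H](OC(=O)/C(C)=C\C)C[C@]2(C)[C@@H](Cc3occc3C)C(C=O)=CC[C@H]2C1(C)C | intermediate
19 | 12,15-epidioxy endoperoxide of 18 (2,3,7-trioxabicyclo[2.2.1]hept-5-ene) | C/C=C(/C)C(=O)O[C@@H]1[C@H](OC(=O)/C(C)=C\C)C[C@]2(C)[C@@H](CC34OOC(O3)C=C4C)C(C=O)=CC[C@H]2C1(C)C | intermediate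
20 | 2α,3α-bis(angeloyloxy)-12-hydroxy-17-oxolabda-7,13-dien-15,12-olide | C/C=C(/C)C(=O)O[C@@H]1[C@H](OC(=O)/C(C)=C\C)C[C@]2(C)[C@@H](CC3(O)OC(=O)C=C3C)C(C=O)=CC[C@H]2C1(C)C | intermediate
21 | potassium (13Z)-2α,3α-bis(angeloyloxy)-12,17-dioxolabda-7,13-dien-15-oate | C/C=C(/C)C(=O)O[C@@H]1[C@H](OC(=O)/C(C)=C\C)C[C@]2(C)[C@@H](CC(=O)/C(C)=C\C(=O)[O-])C(C=O)=CC[C@H]2C1(C)C.[K+] | intermediate
22 | methyl (13Z)-2α,3α-bis(angeloyloxy)-12,17-dioxolabda-7,13-dien-15-oate | C/C=C(/C)C(=O)O[C@@H]1[C@H](OC(=O)/C(C)=C\C)C[C@]2(C)[C@@H](CC(=O)/C(C)=C\C(=O)OC)C(C=O)=CC[C@H]2C1(C)C | target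

**Step count and risks**

Total steps: 14. Longest linear sequence: 13 (steps 1–7 and 9–14; step 8 makes the furan fragment).

Step 3. The C4 cation may lose a proton toward C5 or suffer a hydride shift before the weakly nucleophilic alkyne adds, which would erode the C5 configuration, or the acid may add to the alkyne first. The fallback uses a stronger π-nucleophile and a Lewis acid instead of a superacid. It sets out from 3: alkylation of its lithium enolate with (Z)-(3-bromoprop-1-en-1-yl)trimethylsilane should give 6-methyl-6-[(Z)-3-(trimethylsilyl)allyl]carvone F1. Dry HCl in CH2Cl2 at −78 °C adds to the isopropenyl group to give the tertiary chloride F2. SnCl4 in CH2Cl2 at −78 °C ionises the chloride, and the vinylsilane closes ring A through its silicon-bearing carbon C3 (vinylsilane-terminated cation cyclisation); loss of silicon from the β-silyl cation gives the C2=C3 alkene. This returns to the route at 7, and steps 3 and 4 are not needed.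

Step 11. Acylation of the axial 3α-hydroxyl next to the gem-dimethyl carbon may stop at the mono-ester, and forcing it may isomerise angelate to tiglate. The fallback builds the Z-alkene after the ester bond is made. It sets out from 15: carbodiimide esterification (EDC, DMAP, CH2Cl2) with 2-[bis(2,2,2-trifluoroethoxy)phosphoryl]propanoic acid gives the 2α,3α-bis(phosphonopropionate) F3. Still–Gennari olefination (KHMDS, 18-crown-6, THF, −78 °C, acetaldehyde) then forms both Z-2-methylbut-2-enoates and returns to the route at 16.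

Step 12. The selenium oxidant may attack the electron-rich furan or the furfuryl-type C11–H bonds instead of C17, or oxidise the ring methylene C6. The fallback runs the allylic oxidation on a furan-free substrate. It sets out from 16: photooxygenation under the conditions of step 13, where the furan should react far faster than the trisubstituted alkene at −78 °C, gives 2α,3α-bis(angeloyloxy)-12-hydroxylabda-7,13-dien-15,12-olide F4. Methylation as in step 14 gives methyl (13Z)-2α,3α-bis(angeloyloxy)-12-oxolabda-7,13-dien-15-oate F5. SeO2/t-BuOOH then gives methyl (13Z)-2α,3α-bis(angeloyloxy)-17-hydroxy-12-oxolabda-7,13-dien-15-oate F6, and MnO2 oxidation returns to the route at 22.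

Further compounds
F1 | step 3 | 6-methyl-6-[(Z)-3-(trimethylsilyl)prop-2-en-1-yl]carvone (silylallyl trans to isopropenyl) | C[Si](C)(C)/C=C\C[C@]1(C)C(=O)C(C)=CC[C@H]1C(C)=C
F2 | step 3 | tertiary chloride from F1 (2-chloropropan-2-yl on C5) | C[Si](C)(C)/C=C\C[C@]1(C)C(=O)C(C)=CC[C@H]1C(C)(C)Cl
F3 | step 11 | 2α,3α-bis{2-[bis(2,2,2-trifluoroethoxy)phosphoryl]propanoyloxy}-12,15-epoxylabda-7,12,14-triene | CC(P(=O)(OCC(F)(F)F)OCC(F)(F)F)C(=O)O[C@@H]1[C@H](OC(=O)C(C)P(=O)(OCC(F)(F)F)OCC(F)(F)F)C[C@]2(C)[C@@H](Cc3occc3C)C(C)=CC[C@H]2C1(C)C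
F4 | step 12 | 2α,3α-bis(angeloyloxy)-12-hydroxylabda-7,13-dien-15,12-olide | C/C=C(/C)C(=O)O[C@@H]1[C@H](OC(=O)/C(C)=C\C)C[C@]2(C)[C@@H](CC3(O)OC(=O)C=C3C)C(C)=CC[C@H]2C1(C)C
F5 | step 12 | methyl (13Z)-2α,3α-bis(angeloyloxy)-12-oxolabda-7,13-dien-15-oate | C/C=C(/C)C(=O)O[C@@H]1[C@H](OC(=O)/C(C)=C\C)C[C@]2(C)[C@@H](CC(=O)/C(C)=C\C(=O)OC)C(C)=CC[C@H]2C1(C)C
F6 | step 12 | methyl (13Z)-2α,3α-bis(angeloyloxy)-17-hydroxy-12-oxolabda-7,13-dien-15-oate | C/C=C(/C)C(=O)O[C@@H]1[C@H](OC(=O)/C(C)=C\C)C[C@]2(C)[C@@H](CC(=O)/C(C)=C\C(=O)OC)C(CO)=CC[C@H]2C1(C)C
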